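| flask | Q | G | Z | E | remark |
|---|---|---|---|---|---|
| ash | 0.025 M | 0.030 M | 2.5 mM | 0.36 mM | run made earlier |
| elm | 0.10 M | 0.030 M | 2.5 mM | 0.36 mM | run made earlier |
| maple | 0.050 M | 0.030 M | 5 mM | 0.36 mM | run made earlier |
| flask | 0.050 M | 0.0300 M | 2.50 mM | 0.36 mM |  |

| run | time / min | D / % |
|---|---|---|
| ash | 0.250 | 8.1 |
| ash | 0.667 | 15.2 |
| ash | 1.33 | 20.6 |
| ash | 2.00 | 21.9 |
| ash | 3.00 | 22.3 |
| ash | 4.00 | 21.9 |
| ash | 5.00 | 22.1 |
| elm | 0.250 | 3.9 |
| elm | 0.667 | 7.8 |
| elm | 1.33 | 13.8 |
| elm | 2.00 | 15.8 |
| elm | 3.00 | 18.2 |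
| elm | 4.00 | 20.0 |
| elm | 5.00 | 20.5 |
| maple | 0.417 | 7.2 |
| maple | 0.667 | 8.5 |
| maple | 1.33 | 10.7 |
| maple | 2.50 | 10.9 |
| maple | 5.00 | 11.5 |

(readings scatter by 0.5 percentage points)

- the analysis behind the earlier runs scatters by 0.5 percentage points, standard deviation
- reactions considered so far: G + E -> L; Q + L <-> J; J -> E + D; L + Z -> X
- no earlier run changes the charge of E; that part of a forecast is a guess
- no earlier run changes the charge of G; that part of a forecast is a guess

1. apparent order in G when 5.0% of the Q are converted (percent change of the rate of making D for one percent more G charged)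
2. factor on the rate of making D when 5.0% of the Q are converted if E is charged twice over

- You asked how the rate of making D at 5.0% conversion answers to G and to E.
- I took the rate of making D over the rate of losing catalyst to X. Time drops out of that ratio, and with J following L, L drops out too, which leaves D per catalyst lost proportional to [Q]/[Z], for which I put in the charged concentrations.
- The last ash reading, 22.1% at 5.00 min, taking the E of ash as lost, gave s = 1.53, the moles of D made per mole of E lost to X, divided by [Q]/[Z].
- Q cancels from the plateau as a share of Q, which is s[E]/[Z]. For maple that gave 11.1%, against a reading of 11.5% with a scatter of 0.5 percentage points.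
- For this flask, I reckoned a plateau share of 22.1%. At 5.0% conversion, I reckoned the fraction of catalyst outside X as 1 minus that conversion over the plateau share, which gave 0.774, and 0.887 with E doubled. Taking the rate as proportional to that catalyst, my factor was 2.29.
- The forecast gave 2.25 for doubled E, slightly below my factor, and 0.35 for the order in G, which it called “poorly defined”. The earlier runs kept G at one charge, so I made no reckoning of my own for that order.

    G + E → L (k = 45.0 M⁻¹ s⁻¹)
    Q + L ⇌ J (K = 6.50 M⁻¹, k = 66.0 M⁻¹ s⁻¹)
    J → E + D (k = 13.0 s⁻¹)
    L + Z → X (k = 23.0 M⁻¹ s⁻¹)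

- This flask gave an order in G of 0.62, higher than the forecast, and a factor of 2.27 for doubled E. At 0.600 min in this flask E held 27.4% of the catalyst, above L at 17.6% and J at 2.21%. At that moment s turned the 11.9% of D into 54.1% of the catalyst in X, and this flask held 52.8% there.

The runs are simulated with made-up constants, and the scatter is random.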